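The C7–C1' bond is made by carbonyl addition, not by aryl–aryl coupling. Ring C is carried as a 4-aryl-4-hydroxy-3-methylcyclohexa-2,5-dienone whose carbinol carbon is C1'. The key step exploits ring D (C5'–C8'), which is bare except for the 5'-oxygen peri to O4'. A Diels–Alder reaction of 1-isopropoxycyclohexa-1,3-diene with the methyl-free C4a'=C8a' alkene of this quinol forms C4a'–C5' and C8a'–C8' in one operation. It closes ring D as a bicyclo[2.2.2]octene and brings in O5' as an isopropyl ether, distinct from the ketone oxygen O4'. Loss of water, O-methylation, loss of ethylene and BCl3 cleavage then lead to the target.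

Key step: step 10

Assumption: the SMILES string defines the target and has no descriptor for the C7–C1' axis, so the route is planned for the racemic biaryl. The ent atropisomer would be separated from the final product on a chiral phase, because the heat of step 13 would erase any earlier enrichment.

Atom labels: primed locants are those of the naphthalene of the target and are used for the same carbons in all precursors. Ring C is C1'–C4', C4a', C8a'. Ring D is C4a', C5'–C8', C8a'.

Step 1
Reactants: 1 2',6'-dihydroxyacetophenone
Product: 2 2-acetyl-3-hydroxyphenyl trifluoromethanesulfonate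
Conditions: Tf2O (1.0 equiv), pyridine, CH2Cl2, −78 → 0 °C
Reagents that add atoms: trifluoromethanesulfonic anhydride, O=S(=O)(OS(=O)(=O)C(F)(F)F)C(F)(F)F
Why: O-Sulfonylation of a phenol: the two hydroxy groups of 1 are equivalent, and after the first triflation the ring is electron-poor and the remaining OH is hydrogen-bonded to the acetyl oxygen, so the reaction should stop at the monotriflate.

Step 2
Reactants: 2 2-acetyl-3-hydroxyphenyl trifluoromethanesulfonate; 3 propyne
Product: 4 1-[2-hydroxy-6-(prop-1-yn-1-yl)phenyl]ethan-1-one
Conditions: propyne (2 equiv, THF solution), PdCl2(PPh3)2 (3 mol %), CuI (5 mol %), Et3N, DMF, 50 °C, sealed tube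
Reagents that add atoms: none
Why: Sonogashira coupling: the triflate ortho to the acetyl group adds readily to zerovalent palladium, and the chelated phenol is a spectator that sits too far from the alkyne to cyclise onto it.

Step 3
Reactants: 4 1-[2-hydroxy-6-(prop-1-yn-1-yl)phenyl]ethan-1-one
Product: 6 1,3-dimethylisoquinolin-8-ol, via ketimine 5 (not isolated)
Conditions: NH3 (7 M in MeOH), 90 °C, sealed tube
Reagents that add atoms: ammonia, N
Why: Isoquinoline synthesis from a 2-alkynylaryl ketone: ammonia condenses with the ketone to the hydrogen-bond-stabilised ketimine 5, whose nitrogen closes onto the alkyne in the 6-endo-dig mode, and aromatisation makes the closure irreversible.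

Step 4
Reactants: 6 1,3-dimethylisoquinolin-8-ol
Product: 7 7-bromo-1,3-dimethylisoquinolin-8-ol
Conditions: NBS (1.0 equiv), iPr2NH (0.2 equiv), CH2Cl2, −20 °C → rt, dark
Reagents that add atoms: N-bromosuccinimide, O=C1CCC(=O)N1Br
Why: Amine-mediated ortho-bromination of a phenol: the N-bromoamine formed from NBS and iPr2NH is held by a hydrogen bond to the 8-OH, which the peri C1 methyl group turns towards C7, so bromine should go to C7 and not to the para position C5, as in the conversion of 1-naphthol into 2-bromo-1-naphthol.

Step 5
Reactants: 7 7-bromo-1,3-dimethylisoquinolin-8-ol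
Product: 8 8-(benzyloxy)-7-bromo-1,3-dimethylisoquinoline
Conditions: BnBr (1.1 equiv), K2CO3, DMF, rt
Reagents that add atoms: benzyl bromide, BrCc1ccccc1
Why: Williamson ether synthesis: the phenoxide outruns the ring nitrogen, which is flanked by two methyl groups, and benzyl is chosen because it tolerates magnesium reagents and acid and is removed together with isopropyl in the last step.

Step 6
Reactants: 9 4-methoxy-2-methylphenol
Product: 10 4,4-dimethoxy-2-methylcyclohexa-2,5-dien-1-one
Conditions: PhI(OAc)2 (1.05 equiv), MeOH, 0 °C
Reagents that add atoms: methanol, CO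
Why: Oxidative dearomatisation of a 4-alkoxyphenol with a hypervalent iodine reagent: two-electron oxidation gives a cation stabilised by the para methoxy group, which methanol traps at C4 to give the p-quinone monoketal with its free carbonyl next to the methyl-bearing carbon.

Step 7
Reactants: 8 8-(benzyloxy)-7-bromo-1,3-dimethylisoquinoline; 10 4,4-dimethoxy-2-methylcyclohexa-2,5-dien-1-one
Product: 13 4-[8-(benzyloxy)-1,3-dimethylisoquinolin-7-yl]-4-hydroxy-3-methylcyclohexa-2,5-dien-1-one (racemic), via arylmagnesium chloride 11 (not isolated), via quinol dimethyl ketal 12 (not isolated)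
Conditions: iPrMgCl·LiCl (1.1 equiv), THF, 0 °C → rt; LaCl3·2LiCl (1 equiv), 10 (1.2 equiv), −40 → 0 °C; 1 M aq. HCl, THF, 0 °C; aq. NaHCO3
Reagents that add atoms: isopropylmagnesium chloride–lithium chloride, CC(C)[Mg]Cl.[Li+].[Cl-] (MgCl of 11 only); water, O (carbonyl oxygen of 13)
Why: Bromine–magnesium exchange is fast next to the coordinating 8-benzyloxy group and, unlike lithiation, spares the acidic C1 methyl group; 11 then adds 1,2 to the only carbonyl of 10 (Grignard addition, with LaCl3·2LiCl favouring carbonyl attack over conjugate addition), the enantiotopic carbonyl faces give C1' as a racemate, and dilute acid hydrolyses the bis-allylic ketal of 12 far faster than it can ionise the carbinol.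

Step 8
Reactants: 14 isopropoxybenzene
Product: 15 1-isopropoxycyclohexa-1,4-diene
Conditions: Li (2.5 equiv), liq. NH3, tBuOH, THF, −78 → −33 °C; NH4Cl
Reagents that add atoms: none
Why: Birch reduction: donor-substituted arenes take up hydrogen at the 2- and 5-positions, which leaves the alkoxy group on one of the two isolated double bonds.

Step 9
Reactants: 15 1-isopropoxycyclohexa-1,4-diene
Product: 16 1-isopropoxycyclohexa-1,3-diene
Conditions: KOtBu (0.1 equiv), DMSO, rt; distillation
Reagents that add atoms: none
Why: Base-catalysed alkene isomerisation: reversible deprotonation of the doubly allylic CH2 group moves the isolated double bond into conjugation with the enol ether, and any unconjugated isomer left at equilibrium is inert in step 10.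

Step 10
Reactants: 13 4-[8-(benzyloxy)-1,3-dimethylisoquinolin-7-yl]-4-hydroxy-3-methylcyclohexa-2,5-dien-1-one; 16 1-isopropoxycyclohexa-1,3-diene
Product: 17 rac-4-[8-(benzyloxy)-1,3-dimethylisoquinolin-7-yl]-4-hydroxy-8-isopropoxy-3-methyl-4a,5,8,8a-tetrahydro-5,8-ethanonaphthalen-1(4H)-one, the endo adduct. H-4a' and H-8a' are cis and lie on the face of ring C that bears the isoquinolinyl group. The 1'-OH and both new C–C bonds lie on the other face. The C6'=C7' bridge sits under ring C and the CH2CH2 bridge points away from it.
Conditions: 16 (5 equiv), BHT (1 mol %), CH2Cl2, 12 kbar, 40 °C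
Reagents that add atoms: none
Why: The reaction is a concerted, suprafacial [4+2] cycloaddition of normal electron demand between the HOMO of the donor-substituted diene 16 and the LUMO of the cross-conjugated dienone 13, and its strongly negative activation volume lets pressure replace the heat or Lewis acid that the enol ether and the quinol would not tolerate. The closest known reactions are the Diels–Alder additions of cyclic dienes to 4-alkyl-4-hydroxycyclohexa-2,5-dienones and those of 1-alkoxycyclohexa-1,3-dienes to enones and quinones. Ring D (C4a'–C5'–C6'–C7'–C8'–C8a') closes by intermolecular cycloaddition, four carbons coming from the diene and two from the dienophile, and it appears as a bicyclo[2.2.2]octene because C5' and C8' are already linked by the CH2CH2 unit of 16. C4a' and C8a' become cis because addition to the ring alkene is suprafacial, their sense relative to C1' follows from attack on the face that carries the small OH and not the isoquinolinyl group, and C5' and C8' are fixed by the endo alignment, which places ring C under the new C6'=C7' bond. Site selectivity comes from the C2' methyl group, which makes C2'=C3' trisubstituted and more electron-rich so that only C4a'=C8a' reacts; orientation follows the ortho rule, the unsubstituted diene terminus with the larger HOMO coefficient bonding to the β-carbon C8a' and the alkoxy-bearing terminus to C4a', which also keeps the fully substituted diene carbon away from the crowded C1'. All four new stereocentres are erased later, so only site and orientation matter for the target.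

Step 11
Reactants: 17 endo Diels–Alder adduct
Product: 18 4-[8-(benzyloxy)-1,3-dimethylisoquinolin-7-yl]-8-isopropoxy-3-methyl-5,8-dihydro-5,8-ethanonaphthalen-1-ol (racemic at the bridgeheads C5' and C8'; possibly two rotamers about C7–C1')
Conditions: CF3CO2H–CH2Cl2 (1:4), 0 °C → rt; aq. NaHCO3
Reagents that add atoms: none
Why: Acid-catalysed dehydrative aromatisation: enolisation of the C4' ketone towards C4a' and loss of water from C1' and C8a' (H-8a' is trans to the hydroxy group) are both acid-catalysed and are driven by the aromaticity of ring C, as with arene hydrates; C1', C4a' and C8a' lose their stereochemistry, the hindered C7–C1' axis appears without control, and the ethers and the C6'=C7' alkene should survive this acid.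

Step 12
Reactants: 18 ethano-bridged 4'-phenol
Product: 19 8-(benzyloxy)-7-(5-isopropoxy-4-methoxy-2-methyl-5,8-dihydro-5,8-ethanonaphthalen-1-yl)-1,3-dimethylisoquinoline
Conditions: MeI (1.1 equiv), Cs2CO3, DMF, 0 °C → rt
Reagents that add atoms: iodomethane, CI
Why: Williamson O-methylation: the only free OH is the C4' phenol, whose caesium salt reacts with MeI much faster than the hindered ring nitrogen, and O5' cannot compete because it is still an isopropyl ether.

Step 13
Reactants: 19 ethano-bridged 4'-methyl ether
Product: 20 8-(benzyloxy)-7-(5-isopropoxy-4-methoxy-2-methylnaphthalen-1-yl)-1,3-dimethylisoquinoline (racemic axis)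
Conditions: Ph2O, 250 °C, Ar, sealed vessel (microwave)
Reagents that add atoms: none
Why: Alder–Rickert reaction (retro-Diels–Alder): the benzo-fused bicyclo[2.2.2]octadiene expels its CH2CH2 bridge as ethylene in a concerted cycloreversion driven by gas loss and by aromatisation of ring D, the bridgehead oxygen stays on C5', both bridgehead stereocentres vanish, and any rotamers converge on racemic 20.

Step 14
Reactants: 20 protected naphthylisoquinoline
Product: 21 7-(5-hydroxy-4-methoxy-2-methylnaphthalen-1-yl)-1,3-dimethylisoquinolin-8-ol (target constitution, racemic axis)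
Conditions: BCl3 (6 equiv), C6HMe5 (3 equiv), CH2Cl2, −78 → 0 °C; H2O
Reagents that add atoms: none
Why: Lewis-acid ether cleavage: BCl3 removes aryl benzyl and aryl isopropyl ethers, whose alkyl groups leave as stabilised cation-like fragments, while the aryl methyl ether at C4' resists at or below 0 °C, and pentamethylbenzene traps the benzyl cation before it can alkylate the naphthol.

Compound list
1 | 2',6'-dihydroxyacetophenone | CC(=O)c1c(O)cccc1O | starting material
2 | 2-acetyl-3-hydroxyphenyl trifluoromethanesulfonate | CC(=O)c1c(O)cccc1OS(=O)(=O)C(F)(F)F | intermediate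
3 | propyne | CC#C | starting material
4 | 1-[2-hydroxy-6-(prop-1-yn-1-yl)phenyl]ethan-1-one | CC#Cc1cccc(O)c1C(C)=O | intermediate
5 | 2-(1-iminoethyl)-3-(prop-1-yn-1-yl)phenol (ketimine, not isolated) | CC#Cc1cccc(O)c1C(C)=N | intermediate
6 | 1,3-dimethylisoquinolin-8-ol | Cc1cc2cccc(O)c2c(C)n1 | intermediate
7 | 7-bromo-1,3-dimethylisoquinolin-8-ol | Cc1cc2ccc(Br)c(O)c2c(C)n1 | intermediate
8 | 8-(benzyloxy)-7-bromo-1,3-dimethylisoquinoline | Cc1cc2ccc(Br)c(OCc3ccccc3)c2c(C)n1 | intermediate
9 | 4-methoxy-2-methylphenol | COc1ccc(O)c(C)c1 | starting material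
10 | 4,4-dimethoxy-2-methylcyclohexa-2,5-dien-1-one | COC1(OC)C=CC(=O)C(C)=C1 | intermediate
11 | [8-(benzyloxy)-1,3-dimethylisoquinolin-7-yl]magnesium chloride (LiCl complex, not isolated) | Cc1cc2ccc([Mg]Cl)c(OCc3ccccc3)c2c(C)n1 | intermediate
12 | 1-[8-(benzyloxy)-1,3-dimethylisoquinolin-7-yl]-4,4-dimethoxy-2-methylcyclohexa-2,5-dien-1-ol (racemic, one enantiomer drawn; formed as its chloromagnesium alkoxide, not isolated) | COC1(OC)C=C(C)[C@](O)(c2ccc3cc(C)nc(C)c3c2OCc2ccccc2)C=C1 | intermediate
13 | 4-[8-(benzyloxy)-1,3-dimethylisoquinolin-7-yl]-4-hydroxy-3-methylcyclohexa-2,5-dien-1-one (racemic, S enantiomer drawn) | O=C1C=C(C)[C@](O)(c2ccc3cc(C)nc(C)c3c2OCc2ccccc2)C=C1 | intermediate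
14 | isopropoxybenzene | CC(C)Oc1ccccc1 | starting material
15 | 1-isopropoxycyclohexa-1,4-diene | CC(C)OC1=CCC=CC1 | intermediate
16 | 1-isopropoxycyclohexa-1,3-diene | CC(C)OC1=CC=CCC1 | intermediate
17 | endo Diels–Alder adduct, 4-aryl-4-hydroxy-8-isopropoxy-3-methyl-4a,5,8,8a-tetrahydro-5,8-ethanonaphthalen-1(4H)-one (racemic, relative configuration drawn) | O=C1C=C(C)[C@](O)(c4ccc5cc(C)nc(C)c5c4OCc4ccccc4)[C@@H]2[C@H]1[C@@]3(OC(C)C)CC[C@@H]2C=C3 | intermediate
18 | 4-[8-(benzyloxy)-1,3-dimethylisoquinolin-7-yl]-8-isopropoxy-3-methyl-5,8-dihydro-5,8-ethanonaphthalen-1-ol (racemic bridgeheads, axis uncontrolled) | Oc1cc(C)c(-c4ccc5cc(C)nc(C)c5c4OCc4ccccc4)c2c1[C@@]3(OC(C)C)CC[C@@H]2C=C3 | intermediate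
19 | 8-(benzyloxy)-7-(5-isopropoxy-4-methoxy-2-methyl-5,8-dihydro-5,8-ethanonaphthalen-1-yl)-1,3-dimethylisoquinoline (racemic bridgeheads, axis uncontrolled) | COc1cc(C)c(-c4ccc5cc(C)nc(C)c5c4OCc4ccccc4)c2c1[C@@]3(OC(C)C)CC[C@@H]2C=C3 | intermediate
20 | 8-(benzyloxy)-7-(5-isopropoxy-4-methoxy-2-methylnaphthalen-1-yl)-1,3-dimethylisoquinoline (racemic axis) | COc1cc(C)c(-c2ccc3cc(C)nc(C)c3c2OCc2ccccc2)c2cccc(OC(C)C)c12 | intermediate
21 | 7-(5-hydroxy-4-methoxy-2-methylnaphthalen-1-yl)-1,3-dimethylisoquinolin-8-ol | COc1cc(C)c(-c2ccc3cc(C)nc(C)c3c2O)c2cccc(O)c12 | target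

Total step count: 14. The isoquinoline branch takes 5 steps, the monoketal 1, the union 1, the diene 2, the key step 1 and the endgame 4.
Longest linear sequence: 11 steps (1 → 2 → 4 → 6 → 7 → 8 → 13 → 17 → 18 → 19 → 20 → 21).

Steps most likely to fail

Step 10. The cycloaddition may be too slow, because the bond to C8a' must form next to the fully substituted C1'. The diene could then be lost first through isomerisation, hydrolysis or disproportionation. In the fallback ring D is bought instead of built, and the carbonyl-addition logic for C7–C1' is kept. The fallback sets out from 8 (through 11) and returns at 20. Commercial plumbagin (5-hydroxy-2-methyl-1,4-naphthoquinone) is O-alkylated with 2-iodopropane and Ag2O in CH2Cl2 to 5-isopropoxy-2-methyl-1,4-naphthoquinone F1. The arylmagnesium chloride 11, made from 8 as in step 7, should add to the C1 carbonyl of F1, because C4=O is deactivated by the ortho alkoxy donor and screened by the peri isopropoxy group. This gives 4-aryl-4-hydroxy-8-isopropoxy-3-methylnaphthalen-1(4H)-one F2. Zn in AcOH reduces this p-quinol with loss of water to 4-aryl-8-isopropoxy-3-methylnaphthalen-1-ol F3 (reductive aromatisation). MeI and Cs2CO3 in DMF then give 20.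

Step 13. The cycloreversion gains only the aromaticity of the second ring of a naphthalene and therefore needs about 250 °C. At that temperature, homolysis or migration of the benzyl ether may compete. The fallback sets out from 19 and returns at 21, using anionic acceleration instead of heat. BCl3 and C6HMe5 (CH2Cl2, −78 °C → rt) remove the benzyl group and cleave the isopropyl side of the bridgehead ether, since the bridgehead carbon can neither ionise nor be attacked from the rear. This gives 7-(5-hydroxy-4-methoxy-2-methyl-5,8-dihydro-5,8-ethanonaphthalen-1-yl)-1,3-dimethylisoquinolin-8-ol F4. KH (3 equiv) and 18-crown-6 in dioxane at 60–100 °C form the bridgehead alkoxide. Its oxyanion weakens the adjacent C5'–CH2 bond and should strongly accelerate ethylene loss, an oxyanion-accelerated retro-Diels–Alder reaction as known for bridgehead-oxido anthracene adducts. Acidification gives 21 directly.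

Step 4. Ortho/para selectivity may be poor, with attack at C5 or double bromination. The fallback sets out from 6 and returns at 7, using a removable blocking group at C5. Oleum (20 % SO3, 0 °C → rt) sulfonates 6 at C5, the position favoured both by the para OH and by the isoquinoline nucleus. This gives 8-hydroxy-1,3-dimethylisoquinoline-5-sulfonic acid F5. Br2 in aqueous AcOH can then only enter at C7 and gives 7-bromo-8-hydroxy-1,3-dimethylisoquinoline-5-sulfonic acid F6. This is the logic by which 7-halo-8-hydroxyquinoline-5-sulfonic acids are made. Protodesulfonation in hot dilute H2SO4 (about 140 °C) gives 7.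

Further compounds
F1 | step 10 | 5-isopropoxy-2-methyl-1,4-naphthoquinone | CC1=CC(=O)c2c(OC(C)C)cccc2C1=O
F2 | step 10 | 4-[8-(benzyloxy)-1,3-dimethylisoquinolin-7-yl]-4-hydroxy-8-isopropoxy-3-methylnaphthalen-1(4H)-one (racemic, one enantiomer drawn) | O=C1C=C(C)[C@](O)(c3ccc4cc(C)nc(C)c4c3OCc3ccccc3)c2cccc(OC(C)C)c12
F3 | step 10 | 4-[8-(benzyloxy)-1,3-dimethylisoquinolin-7-yl]-8-isopropoxy-3-methylnaphthalen-1-ol | Oc1cc(C)c(-c3ccc4cc(C)nc(C)c4c3OCc3ccccc3)c2cccc(OC(C)C)c12
F4 | step 13 | 7-(5-hydroxy-4-methoxy-2-methyl-5,8-dihydro-5,8-ethanonaphthalen-1-yl)-1,3-dimethylisoquinolin-8-ol (racemic bridgeheads) | COc1cc(C)c(-c4ccc5cc(C)nc(C)c5c4O)c2c1[C@@]3(O)CC[C@@H]2C=C3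
F5 | step 4 | 8-hydroxy-1,3-dimethylisoquinoline-5-sulfonic acid | Cc1cc2c(S(=O)(=O)O)ccc(O)c2c(C)n1
F6 | step 4 | 7-bromo-8-hydroxy-1,3-dimethylisoquinoline-5-sulfonic acid | Cc1cc2c(S(=O)(=O)O)cc(Br)c(O)c2c(C)n1
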